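**Retrosynthetic overview**
- The route rests on hexasubstituted ring A (C1 OMe, C2 Me, C3 OH, C4 bridge CH2, C5 OMe, C6 isobutyryl). C1–C4 are the diene carbons of an O-methylated 2-methylcyclohexane-1,3-dione and C5–C6 are the two alkyne carbons of a methoxy ynone. A Diels–Alder addition followed by loss of ethylene (Alder–Rickert) forms C4–C5 and C1–C6 and delivers ring A with all six substituents in place.
- Ring B is bought as an aromatic ring (2-methylphloroglucinol), formylated and tribenzylated. The formyl carbon becomes the bridge CH2 through an aldol condensation with the kinetic enolate of the dione methyl enol ether. A 2,4,6-trialkoxybenzyl halide is avoided because it would ionise and self-alkylate.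
- Rhodium-catalysed 1,4-hydrosilylation of the resulting arylidene enone gives the 1-methoxy-3-silyloxycyclohexa-1,3-diene directly. The ynone comes from lithium methoxyacetylide and the Weinreb amide of isobutyric acid.
- After ring A is made: Friedel–Crafts isobutyrylation at C5' of ring B, desilylation, hydrogenolysis.
- Ring order: ring B (purchased), then ring A by cycloaddition and cycloreversion.

Key step: step 8

Remark: the target is achiral. Aldol 8, mesylate 9, adduct 16 and fallback compounds F7 and F8 are racemic or diastereomeric mixtures whose stereocentres are erased downstream, so their SMILES carry no stereodescriptors. N-methoxy-N-methylisobutyramide is taken as a purchased compound.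

**Route**

Step 1
Reactants: 1 2-methylphloroglucinol
Product: 3 2,4,6-trihydroxy-3-methylbenzaldehyde, via aryl iminium chloride 2 (not isolated)
Conditions: POCl3 (1.1 equiv), DMF, EtOAc, 0 °C to rt; then H2O, 60 °C
Reagents that add atoms: N,N-dimethylformamide, CN(C)C=O (formyl carbon); water, O (aldehyde oxygen)
Why: Vilsmeier–Haack formylation should occur once on the very electron-rich ring, the two free positions of 1 being equivalent by symmetry, and the formyl group both supplies the future bridge carbon and damps the ring against C-benzylation in step 2.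

Step 2
Reactants: 3 2,4,6-trihydroxy-3-methylbenzaldehyde
Product: 4 2,4,6-tris(benzyloxy)-3-methylbenzaldehyde
Conditions: BnBr (3.5 equiv), K2CO3, Bu4NI (cat.), DMF, 60 °C
Reagents that add atoms: benzyl bromide, BrCc1ccccc1
Why: Williamson ether synthesis on the three phenols, with heating to overcome the hydrogen bonds of the two hydroxyls ortho to the aldehyde, should give the tribenzyl ether.

Step 3
Reactants: 5 2-methylcyclohexane-1,3-dione
Product: 6 3-methoxy-2-methylcyclohex-2-en-1-one
Conditions: MeOH, HC(OMe)3, p-TsOH (cat.), rt to 50 °C; Et3N quench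
Reagents that add atoms: methanol, CO; trimethyl orthoformate, COC(OC)OC (its methoxy groups exchange with the solvent, so either may supply the OMe)
Why: Acid-catalysed enol etherification of a cyclic 1,3-dione, with the orthoformate consuming the water, should give a single enol ether because the two carbonyl groups are equivalent.

Step 4
Reactants: 6 3-methoxy-2-methylcyclohex-2-en-1-one; 4 2,4,6-tris(benzyloxy)-3-methylbenzaldehyde
Product: 8 6-{hydroxy[2,4,6-tris(benzyloxy)-3-methylphenyl]methyl}-3-methoxy-2-methylcyclohex-2-en-1-one, via lithium dienolate of 6 7 (not isolated)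
Conditions: LiN(i-Pr)2 (LDA, 1.05 equiv), THF, −78 °C; then 4, −78 °C; AcOH quench at −78 °C
Reagents that add atoms: none
Why: Kinetic deprotonation of the vinylogous ester at the carbon alpha to the carbonyl (Stork–Danheiser regiochemistry) and aldol addition to the non-enolisable aldehyde should form the ring–bridge C–C bond, the two new stereocentres being removed in steps 5 and 6.

Step 5
Reactants: 8 6-{hydroxy[2,4,6-tris(benzyloxy)-3-methylphenyl]methyl}-3-methoxy-2-methylcyclohex-2-en-1-one
Product: 10 (E)-6-{[2,4,6-tris(benzyloxy)-3-methylphenyl]methylidene}-3-methoxy-2-methylcyclohex-2-en-1-one, via benzylic mesylate 9 (not isolated)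
Conditions: MsCl, Et3N, CH2Cl2, 0 °C; then DBU, rt
Reagents that add atoms: none
Why: Mesylation and base-induced E1cB elimination (completion of the aldol condensation), helped by the strongly donor-substituted benzylic carbon, should give the conjugated arylidene ketone as the thermodynamically preferred E isomer with the aryl group anti to the carbonyl.

Step 6
Reactants: 10 (E)-6-{[2,4,6-tris(benzyloxy)-3-methylphenyl]methylidene}-3-methoxy-2-methylcyclohex-2-en-1-one
Product: 11 1-methoxy-2-methyl-3-(triethylsilyloxy)-4-{[2,4,6-tris(benzyloxy)-3-methylphenyl]methyl}cyclohexa-1,3-diene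
Conditions: Et3SiH (1.5 equiv), RhCl(PPh3)3 (2 mol%), benzene, 60 °C; filtration through Et3N-deactivated silica
Reagents that add atoms: triethylsilane, CC[SiH](CC)CC
Why: Rhodium-catalysed 1,4-hydrosilylation of an α,β-unsaturated ketone with a monohydrosilane (Ojima conditions) should deliver hydride to the benzylic carbon and silicon to oxygen, giving the silyl enol ether regiospecifically without strong base while the tetrasubstituted, donor-substituted vinylogous ester double bond is left alone.

Step 7
Reactants: 12 chloroacetaldehyde dimethyl acetal; 13 N-methoxy-N-methylisobutyramide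
Product: 15 1-methoxy-4-methylpent-1-yn-3-one, via lithium methoxyacetylide 14 (not isolated)
Conditions: Et2NH, n-BuLi (3 equiv each), THF, 0 °C; 12 (1 equiv), 0 °C; then 13 (0.8 equiv), −78 to 0 °C; cold pH 7 phosphate buffer; bulb-to-bulb distillation
Reagents that add atoms: none
Why: Double elimination (methanol, then HCl) and metalation of 12 by three equivalents of lithium amide gives the alkoxyacetylide, whose addition to the Weinreb amide stops at the chelated tetrahedral adduct (Weinreb ketone synthesis), so the ynone is released only on neutral work-up and an acid-labile propargylic alcohol stage is avoided.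

Step 8
Reactants: 11 1-methoxy-2-methyl-3-(triethylsilyloxy)-4-{[2,4,6-tris(benzyloxy)-3-methylphenyl]methyl}cyclohexa-1,3-diene; 15 1-methoxy-4-methylpent-1-yn-3-one
Product: 17 1-[2,6-dimethoxy-3-methyl-4-(triethylsilyloxy)-5-{[2,4,6-tris(benzyloxy)-3-methylphenyl]methyl}phenyl]-2-methylpropan-1-one, via bicyclo[2.2.2]octadiene adduct 16 (not isolated)
Conditions: 15 (3 equiv), toluene, BHT (cat.), N,O-bis(trimethylsilyl)acetamide (0.2 equiv), sealed tube, 120 °C; then 170 °C
Reagents that add atoms: none
Why: Proposed new method: diene carbon C4, made nucleophilic by both the C1 methoxy group (through the diene) and the C3 silyloxy group, should attack the methoxy-bearing β-carbon of ynone 15 while C1 bonds to the acyl-bearing α-carbon in a concerted but strongly asynchronous (4+2) addition giving adduct 16, which on further heating should expel its saturated two-carbon bridge as ethylene in a retro-Diels–Alder step driven by aromatisation. The closest known reaction type is the Alder–Rickert reaction of 1-alkoxy-3-silyloxycyclohexa-1,3-dienes with acetylenic esters and ketones; new here is the β-methoxy ynone as dienophile, a push–pull alkyne whose LUMO is raised by the oxygen but whose β-carbon stays the electrophilic site, as in the addition–elimination chemistry of β-alkoxy enones. The one ring that is closed, the future ring A, forms by an intermolecular suprafacial (4+2) addition across C1 and C4 of the diene, so no intramolecular closure mode is involved. The two bridgehead stereocentres of 16 are transient and vanish when ethylene is lost, so no stereocentre needs control. The selectivity required is regiochemical (C4 to C5, C1 to C6) and is secured by the matched polarisation of the two partners, while the methyl ynol ether cannot fragment to a ketene by a retro-ene path at the temperature needed.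

Step 9
Reactants: 17 1-[2,6-dimethoxy-3-methyl-4-(triethylsilyloxy)-5-{[2,4,6-tris(benzyloxy)-3-methylphenyl]methyl}phenyl]-2-methylpropan-1-one
Product: 18 1-[2,4,6-tris(benzyloxy)-3-{[2,4-dimethoxy-5-methyl-3-(2-methylpropanoyl)-6-(triethylsilyloxy)phenyl]methyl}-5-methylphenyl]-2-methylpropan-1-one
Conditions: i-PrCOCl (1.5 equiv), SnCl4 (2 equiv), 2,6-di-tert-butyl-4-methylpyridine (2 equiv), CH2Cl2, −78 °C; aq. NaHCO3 quench at −78 °C
Reagents that add atoms: isobutyryl chloride, CC(C)C(Cl)=O
Why: Friedel–Crafts acylation should occur at C5' of ring B, the only unsubstituted aromatic carbon of 17 and one that is ortho, ortho and para to three benzyloxy groups, while the low temperature and the hindered pyridine protect the benzyl and silyl ethers and the acid-sensitive diarylmethane.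

Step 10
Reactants: 18 1-[2,4,6-tris(benzyloxy)-3-{[2,4-dimethoxy-5-methyl-3-(2-methylpropanoyl)-6-(triethylsilyloxy)phenyl]methyl}-5-methylphenyl]-2-methylpropan-1-one
Product: 19 1-[2,4,6-tris(benzyloxy)-3-{[6-hydroxy-2,4-dimethoxy-5-methyl-3-(2-methylpropanoyl)phenyl]methyl}-5-methylphenyl]-2-methylpropan-1-one
Conditions: Bu4NF (1.2 equiv), AcOH (1.2 equiv), THF, 0 °C
Reagents that add atoms: none
Why: Fluoride-mediated desilylation, driven by the Si–F bond and buffered with acetic acid, should free the C3 phenol of ring A without touching benzyl ethers or ketones.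

Step 11
Reactants: 19 1-[2,4,6-tris(benzyloxy)-3-{[6-hydroxy-2,4-dimethoxy-5-methyl-3-(2-methylpropanoyl)phenyl]methyl}-5-methylphenyl]-2-methylpropan-1-one
Product: 20 EANPDB:ROSA_00016
Conditions: H2 (1 atm), 10% Pd/C, EtOAc/MeOH, rt
Reagents that add atoms: none
Why: Catalytic hydrogenolysis of the three benzyl aryl ethers should release the ring B phenols, the two hindered, hydrogen-bonded aryl ketones and the diarylmethane link being inert at one atmosphere in a neutral solvent.

**Compound list**
1 | 2-methylphloroglucinol | Cc1c(O)cc(O)cc1O | starting material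
2 | N-[(2,4,6-trihydroxy-3-methylphenyl)methylidene]-N-methylmethanaminium chloride | C[N+](C)=Cc1c(O)cc(O)c(C)c1O.[Cl-] | intermediate
3 | 2,4,6-trihydroxy-3-methylbenzaldehyde | O=Cc1c(O)cc(O)c(C)c1O | intermediate
4 | 2,4,6-tris(benzyloxy)-3-methylbenzaldehyde | O=Cc1c(OCc2ccccc2)cc(OCc2ccccc2)c(C)c1OCc1ccccc1 | intermediate
5 | 2-methylcyclohexane-1,3-dione | CC1C(=O)CCCC1=O | starting material
6 | 3-methoxy-2-methylcyclohex-2-en-1-one | COC1=C(C)C(=O)CCC1 | intermediate
7 | lithium 4-methoxy-3-methylcyclohexa-1,3-dien-2-olate (kinetic dienolate of 6) | [Li]OC1=CCCC(OC)=C1C | intermediate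
8 | 6-{hydroxy[2,4,6-tris(benzyloxy)-3-methylphenyl]methyl}-3-methoxy-2-methylcyclohex-2-en-1-one (diastereomer mixture, racemic) | COC1=C(C)C(=O)C(CC1)C(O)c1c(OCc2ccccc2)cc(OCc2ccccc2)c(C)c1OCc1ccccc1 | intermediate
9 | methanesulfonate of 8 (diastereomer mixture, racemic) | COC1=C(C)C(=O)C(CC1)C(OS(C)(=O)=O)c1c(OCc2ccccc2)cc(OCc2ccccc2)c(C)c1OCc1ccccc1 | intermediate
10 | (E)-6-{[2,4,6-tris(benzyloxy)-3-methylphenyl]methylidene}-3-methoxy-2-methylcyclohex-2-en-1-one | COC1=C(C)C(=O)/C(CC1)=C/c1c(OCc2ccccc2)cc(OCc2ccccc2)c(C)c1OCc1ccccc1 | intermediate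
11 | 1-methoxy-2-methyl-3-(triethylsilyloxy)-4-{[2,4,6-tris(benzyloxy)-3-methylphenyl]methyl}cyclohexa-1,3-diene | COC1=C(C)C(O[Si](CC)(CC)CC)=C(Cc2c(OCc3ccccc3)cc(OCc3ccccc3)c(C)c2OCc3ccccc3)CC1 | intermediate
12 | chloroacetaldehyde dimethyl acetal | COC(CCl)OC | starting material
13 | N-methoxy-N-methylisobutyramide | CON(C)C(=O)C(C)C | starting material
14 | lithium methoxyacetylide | [Li]C#COC | intermediate
15 | 1-methoxy-4-methylpent-1-yn-3-one | COC#CC(=O)C(C)C | intermediate
16 | 1-[1,3-dimethoxy-6-methyl-5-(triethylsilyloxy)-4-{[2,4,6-tris(benzyloxy)-3-methylphenyl]methyl}bicyclo[2.2.2]octa-2,5-dien-2-yl]-2-methylpropan-1-one (racemic) | COC12CCC(Cc3c(OCc4ccccc4)cc(OCc4ccccc4)c(C)c3OCc3ccccc3)(C(O[Si](CC)(CC)CC)=C1C)C(OC)=C2C(=O)C(C)C | intermediate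
17 | 1-[2,6-dimethoxy-3-methyl-4-(triethylsilyloxy)-5-{[2,4,6-tris(benzyloxy)-3-methylphenyl]methyl}phenyl]-2-methylpropan-1-one | COc1c(C)c(O[Si](CC)(CC)CC)c(Cc2c(OCc3ccccc3)cc(OCc3ccccc3)c(C)c2OCc3ccccc3)c(OC)c1C(=O)C(C)C | intermediate
18 | 1-[2,4,6-tris(benzyloxy)-3-{[2,4-dimethoxy-5-methyl-3-(2-methylpropanoyl)-6-(triethylsilyloxy)phenyl]methyl}-5-methylphenyl]-2-methylpropan-1-one | COc1c(C)c(O[Si](CC)(CC)CC)c(Cc2c(OCc3ccccc3)c(C(=O)C(C)C)c(OCc3ccccc3)c(C)c2OCc3ccccc3)c(OC)c1C(=O)C(C)C | intermediate
19 | 1-[2,4,6-tris(benzyloxy)-3-{[6-hydroxy-2,4-dimethoxy-5-methyl-3-(2-methylpropanoyl)phenyl]methyl}-5-methylphenyl]-2-methylpropan-1-one | COc1c(C)c(O)c(Cc2c(OCc3ccccc3)c(C(=O)C(C)C)c(OCc3ccccc3)c(C)c2OCc3ccccc3)c(OC)c1C(=O)C(C)C | intermediate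
20 | EANPDB:ROSA_00016, 1-[2,4,6-trihydroxy-3-{[6-hydroxy-2,4-dimethoxy-5-methyl-3-(2-methylpropanoyl)phenyl]methyl}-5-methylphenyl]-2-methylpropan-1-one | COc1c(C)c(O)c(Cc2c(O)c(C)c(O)c(C(=O)C(C)C)c2O)c(OC)c1C(=O)C(C)C | target

**Step count and risks**

Total step count: 11. Longest linear sequence: 9 steps (steps 1, 2, 4, 5, 6, 8, 9, 10, 11, from 1 to 20).

Steps most likely to fail:

1. Step 8 (Alder–Rickert with the methoxy ynone). The donor-substituted alkyne may add too slowly to a diene that is substituted at both termini. Thermal 1,5-hydrogen shift of the diene, hydrolytic loss of the silyl enol ether, (2+2) addition or polymerisation of the ynone could then outrun the cycloaddition.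
Fallback: this sets out from 1 and comes back at 20, building ring A by classical aromatic chemistry and forming the bridge last. Friedel–Crafts acylation of 1 (isobutyryl chloride, AlCl3, nitrobenzene/CH2Cl2) would give 1-(2,4,6-trihydroxy-3-methylphenyl)-2-methylpropan-1-one F1. Selective benzylation of its unchelated para hydroxyl (one equivalent of BnBr, K2CO3, acetone) would give 1-[4-(benzyloxy)-2,6-dihydroxy-3-methylphenyl]-2-methylpropan-1-one F2. Methylation of both chelated ortho hydroxyls (Me2SO4, K2CO3, acetone, reflux) would give 1-[4-(benzyloxy)-2,6-dimethoxy-3-methylphenyl]-2-methylpropan-1-one F3. Hydrogenolysis (H2, Pd/C) would give the ring A monomer 1-(4-hydroxy-2,6-dimethoxy-3-methylphenyl)-2-methylpropan-1-one F4. A Mannich reaction at its only free ring carbon, ortho to the phenol (aqueous CH2O, Me2NH, EtOH), would give 1-{3-[(dimethylamino)methyl]-4-hydroxy-2,6-dimethoxy-5-methylphenyl}-2-methylpropan-1-one F5. Heating F5 with a second portion of F1 in dioxane should expel dimethylamine, and the ortho-quinone methide so formed should be captured by the free ring carbon of F1 to give 20 directly. This is the known Mannich-base coupling used for methylene-bridged acylphloroglucinols.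

2. Step 9 (Friedel–Crafts acylation). Lewis-acid-induced loss of benzyl groups, or protonation at the bridge-bearing carbon of ring B followed by retro-Friedel–Crafts cleavage of the diarylmethane, may compete with acylation.
Fallback: this sets out from 17 and comes back at 18. Vilsmeier–Haack formylation (POCl3, DMF, 0 to 40 °C, aqueous NaOAc) at C5' would give 2,4,6-tris(benzyloxy)-3-{[2,4-dimethoxy-5-methyl-3-(2-methylpropanoyl)-6-(triethylsilyloxy)phenyl]methyl}-5-methylbenzaldehyde F6. Addition of i-PrMgCl with CeCl3 in THF at −78 °C to the aldehyde would give the secondary alcohol 1-[2,4,6-tris(benzyloxy)-3-{[2,4-dimethoxy-5-methyl-3-(2-methylpropanoyl)-6-(triethylsilyloxy)phenyl]methyl}-5-methylphenyl]-2-methylpropan-1-ol F7; the doubly ortho-substituted ring A ketone is too hindered to add. Dess–Martin oxidation (NaHCO3, CH2Cl2) would then give 18.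

3. Step 6 (1,4-hydrosilylation). Competing 1,2-hydrosilylation of the carbonyl, slow turnover at the hindered benzylic carbon, or hydrolysis of the silyl enol ether during isolation may lower the supply of diene.
Fallback: this sets out from 10 and comes back at 11. Conjugate reduction with [(Ph3P)CuH]6 in wet benzene at rt would give 6-{[2,4,6-tris(benzyloxy)-3-methylphenyl]methyl}-3-methoxy-2-methylcyclohex-2-en-1-one F8. Kinetic deprotonation at the benzyl-bearing carbon (LiN(i-Pr)2, THF, −78 °C) and O-silylation with Et3SiCl would give 11.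

**Further compounds**
F1 | step 8 | 1-(2,4,6-trihydroxy-3-methylphenyl)-2-methylpropan-1-one | CC(C)C(=O)c1c(O)cc(O)c(C)c1O
F2 | step 8 | 1-[4-(benzyloxy)-2,6-dihydroxy-3-methylphenyl]-2-methylpropan-1-one | CC(C)C(=O)c1c(O)cc(OCc2ccccc2)c(C)c1O
F3 | step 8 | 1-[4-(benzyloxy)-2,6-dimethoxy-3-methylphenyl]-2-methylpropan-1-one | CC(C)C(=O)c1c(OC)cc(OCc2ccccc2)c(C)c1OC
F4 | step 8 | 1-(4-hydroxy-2,6-dimethoxy-3-methylphenyl)-2-methylpropan-1-one | CC(C)C(=O)c1c(OC)cc(O)c(C)c1OC
F5 | step 8 | 1-{3-[(dimethylamino)methyl]-4-hydroxy-2,6-dimethoxy-5-methylphenyl}-2-methylpropan-1-one | CC(C)C(=O)c1c(OC)c(CN(C)C)c(O)c(C)c1OC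
F6 | step 9 | 2,4,6-tris(benzyloxy)-3-{[2,4-dimethoxy-5-methyl-3-(2-methylpropanoyl)-6-(triethylsilyloxy)phenyl]methyl}-5-methylbenzaldehyde | COc1c(C)c(O[Si](CC)(CC)CC)c(Cc2c(OCc3ccccc3)c(C=O)c(OCc3ccccc3)c(C)c2OCc3ccccc3)c(OC)c1C(=O)C(C)C
F7 | step 9 | 1-[2,4,6-tris(benzyloxy)-3-{[2,4-dimethoxy-5-methyl-3-(2-methylpropanoyl)-6-(triethylsilyloxy)phenyl]methyl}-5-methylphenyl]-2-methylpropan-1-ol (racemic) | COc1c(C)c(O[Si](CC)(CC)CC)c(Cc2c(OCc3ccccc3)c(C(O)C(C)C)c(OCc3ccccc3)c(C)c2OCc3ccccc3)c(OC)c1C(=O)C(C)C
F8 | step 6 | 6-{[2,4,6-tris(benzyloxy)-3-methylphenyl]methyl}-3-methoxy-2-methylcyclohex-2-en-1-one (racemic) | COC1=C(C)C(=O)C(Cc2c(OCc3ccccc3)cc(OCc3ccccc3)c(C)c2OCc3ccccc3)CC1
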